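**Strategy.** Everything rests on cutting C13–C14 of ring A. C13 bears the C15–C17 acrylic acid unit and is tied through C14 to C8, the carbon alpha to the C7 carbonyl of lactone ring B. In retrosynthesis C14 therefore becomes the terminus of an alpha-methylene delta-lactone and C13 the inner carbon of a prenyl-type alkene. One Lewis-acid-triggered cation–olefin conjugate cyclisation then forms C13–C14, closes ring A, sets C13 and C8, and leaves an isopropenyl group for late oxidation. Its precursor 20 is the complete B/C/D spiro keto lactone carrying the exocyclic C8=C14 methylene and a 4-methylpent-3-enyl chain on C9.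

Key step: step 10

Remark: atoms carry ent-kaurane numbers (C1 ketone, C2, C3 OCH, C4 CMe2, C5, C6 OCH2, C7 lactone C=O, C8, C9, C10 spiro, C11–C14, C15–C17 acrylic unit, C20 lactone OCH2). With these numbers the target is 3R,5R,8S,9R,10S,13R.

Assumption: the sense of induction in step 2 is taken from the usual behaviour of rhodium–BINAP catalysts with cyclic enones, and the antipodal ligand would be used if it proved opposite.

Step 1
Reactants: 1 4,4-dimethylcyclohex-2-en-1-one
Product: 2 4,4-dimethylcyclohexa-2,5-dien-1-one
Conditions: DDQ (1.2 equiv), dioxane, reflux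
Reagents that add atoms: none
Why: DDQ dehydrogenation of the enone through its dienol is the standard entry to this cross-conjugated dienone, the quaternary C4 prevents aromatisation, and no stereocentre is formed.

Step 2
Reactants: 2 4,4-dimethylcyclohexa-2,5-dien-1-one; 3 (E)-2-phenylethenylboronic acid
Product: 4 (5R)-4,4-dimethyl-5-[(E)-2-phenylethenyl]cyclohex-2-en-1-one
Conditions: [Rh(OH)(cod)]2 (1.5 mol %), (R)-BINAP (3.3 mol %), dioxane/H2O 10:1, 40 °C, 2 in 1.5-fold excess
Reagents that add atoms: none
Why: This is a Hayashi–Miyaura rhodium-catalysed asymmetric 1,4-addition of an alkenylboronic acid, known for 4,4-disubstituted cyclohexadienones, in which the two enone halves of 2 are equivalent so the BINAP pocket only chooses the alkene face, the R ligand should place the styryl group (a masked C6 hydroxymethyl group) to give 5R, and excess 2 suppresses a second addition.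

Step 3
Reactants: 4 styryl enone
Product: 5 (5R)-6-(hydroxymethylidene)-4,4-dimethyl-5-[(E)-2-phenylethenyl]cyclohex-2-en-1-one (enol of the C10 formyl ketone)
Conditions: NaH, HCO2Et, THF, 0 °C → rt; aq. HCl
Reagents that add atoms: ethyl formate CCOC=O
Why: In this crossed Claisen condensation (formylation) C10 is the only enolisable position, because C4 is quaternary and C2=C3 blocks the other side, so C20 enters regiospecifically and C5 is untouched.

Step 4
Reactants: 5 hydroxymethylidene enone; 6 trimethyl 2-phosphonoacrylate
Product: 7 C10-quaternary keto aldehyde (formyl C20 cis and CH2CH(CO2Me)P(O)(OMe)2 chain C9–C8 trans to the styryl group; C8 epimers)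
Conditions: Et3N (0.2 equiv), CH2Cl2, 0 °C → rt
Reagents that add atoms: none
Why: In this amine-catalysed Michael addition of an acidic 2-formyl ketone to an unhindered, doubly activated acceptor, allylic strain against the exocyclic C20 keeps the styryl group axial so C9 should bond to C10 from the opposite face (C9 trans, C20 cis to C6), and since the addition is reversible this less crowded isomer should also be the equilibrium product.

Step 5
Reactants: 7 keto aldehyde
Product: 9 spiro alpha-phosphono delta-lactone enone (ring B closed; C8 epimers), via hydroxy ester 8 (not isolated)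
Conditions: NaBH4, CH2Cl2/MeOH, −78 °C; then TsOH·H2O (cat.), toluene, 60 °C
Reagents that add atoms: none
Why: Chemoselective borohydride reduction of the non-enolisable, highly electrophilic aldehyde beside the enone at low temperature, followed by acid-catalysed 6-exo-trig lactonisation of the C20 alcohol onto the phosphonate-activated C7 ester, closes ring B without touching C10 or C5.

Step 6
Reactants: 9 spiro phosphono lactone enone
Product: 11 C6 aldehyde, via ozonide 10 (not isolated)
Conditions: O3, CH2Cl2, −78 °C (Sudan Red 7B end point); then Me2S, −78 °C → rt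
Reagents that add atoms: ozone [O-][O+]=O
Why: In this chemoselective ozonolysis, ozone cleaves the electron-rich styryl alkene far faster than the electron-poor enone flanked by C4, and the neutral Me2S work-up avoids epimerisation of the C5 aldehyde.

Step 7
Reactants: 11 C6 aldehyde
Product: 13 B/C/D keto phosphono lactone (C3–O–C6 bridge closed; C8 epimers), via primary alcohol 12 (not isolated)
Conditions: NaBH4, CH2Cl2/MeOH, −78 °C; then DBU (0.3 equiv), CH2Cl2, rt
Reagents that add atoms: none
Why: Low-temperature borohydride reduction again takes the aldehyde before the enone, and the base-catalysed 5-exo-trig oxa-Michael addition of the C6 alcohol can reach C3 only from the face of ring C that carries C6, so ring D closes as a diaxial bridge and C3 is fixed by C5.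

Step 8
Reactants: 13 B/C/D keto phosphono lactone
Product: 16 C8=C9 unsaturated alpha-phosphono spirolactone, via selenide 14 (not isolated), via selenoxide 15 (not isolated)
Conditions: NaH (1.0 equiv), THF, 0 °C; PhSeCl; then 30 % H2O2, pyridine, CH2Cl2, 0 °C → rt
Reagents that add atoms: benzeneselenenyl chloride Cl[Se]c1ccccc1 (PhSe of 14 and 15 only); hydrogen peroxide OO (selenoxide oxygen of 15 only)
Why: In this selenoxide syn elimination, one equivalent of NaH removes only the phosphonate-activated C8 proton (far more acidic than C2–H, so ring D stays closed), selenenylation and oxidation follow, and the only beta hydrogens available are those on C9.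

Step 9
Reactants: 16 unsaturated phosphono spirolactone; 17 5-bromo-2-methylpent-2-ene
Product: 20 alpha-methylene spirolactone bearing the 4-methylpent-3-enyl chain on C9, via Grignard reagent 18 (not isolated), via phosphonate adduct 19 (not isolated)
Conditions: 17, Mg, THF; CuBr·SMe2 (20 mol %), 16, THF, −78 → −30 °C; then (CH2O)n, −30 °C → rt
Reagents that add atoms: formaldehyde C=O (from paraformaldehyde; becomes C14); magnesium [Mg] (in 18 only)
Why: Copper-catalysed 1,4-addition of a Grignard reagent to an alkylidene phosphonoacetate unit, followed by Horner–Wadsworth–Emmons olefination of formaldehyde by the resulting phosphonate anion, is the established tandem route to beta-substituted alpha-methylene lactones and needs no lactone enolate beside the ketone, and C9 is set because the reagent should reach the planar C9 from the ring B face that holds the flat C1 carbonyl, the other face being covered by C5 and the C4 methyl group syn-axial to C9.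

Step 10
Reactants: 20 alpha-methylene spirolactone
Product: 22 isopropenyl spirolactone (15-deoxy target), via aluminium enolate 21 (not isolated)
Conditions: MeAlCl2 (2.5 equiv, hexanes), CH2Cl2, −78 → −20 °C; 2,6-di-tert-butyl-4-methylphenol, −78 °C; aq. potassium sodium tartrate
Reagents that add atoms: methylaluminium dichloride C[Al](Cl)Cl (AlCl2 unit of 21 only; nothing stays in 22)
Why: Proposed new method: MeAlCl2 binds the s-cis-locked C7 carbonyl, the C13=C16 alkene adds through C13 to the free C14 terminus, the tertiary C16 cation gives up a C17 proton that an Al–CH3 bond removes as methane, and enolate 21 is protonated only at the quench. The closest known chemistry is the alkylaluminium-halide-initiated cation–olefin (stepwise formal ene) cyclisation of trisubstituted alkenes onto enones and alpha-substituted acrylates, which has not been reported for an alpha-methylene delta-lactone acceptor. Ring A closes 6-endo-trig at the acceptor (C8 and C14 both become ring members) and exo at the donor alkene (C16 stays outside). C13 follows from a chair-like closure that keeps both large groups, C10 at C9 and the nascent cationic C16 at C13, equatorial and hence trans across the ring, and because a concerted hydrogen transfer to C8 could occur only with C16 axial, a strongly polarising Lewis acid is used to keep the process stepwise. The proton from the bulky phenol should reach C8 along the less encumbered equatorial trajectory, which pushes C7 axial (H8 and H9 cis), and this cis fusion should also be the equilibrium isomer because a trans fusion would turn C11 inward over ring C against the C4 methyl group. The step needs attack on the lactone rather than on the C1 ketone and loss of a methyl rather than the C13 proton: the ketone is neopentyl and screened by the axial C9 branch and the O–C6 bridge while C14 is an open CH2, the Lewis acid is limited to what the ring D ether and the more basic lactone carbonyl consume, and six exposed methyl hydrogens compete with one buried axial C13–H.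

Step 11
Reactants: 22 isopropenyl spirolactone
Product: 24 C15 enal, via allylic alcohol 23 (not isolated)
Conditions: SeO2 (0.3 equiv), t-BuOOH, CH2Cl2, 0 °C → rt; then MnO2, CH2Cl2, rt
Reagents that add atoms: tert-butyl hydroperoxide CC(C)(C)OO (terminal oxygen source, relayed by selenium dioxide O=[Se]=O)
Why: SeO2 allylic oxidation (ene reaction then 2,3-sigmatropic shift), well known for isopropenyl groups on cyclohexanes, functionalises the methyl group, the catalytic room-temperature conditions spare the C2 methylene of the ketone, and MnO2 brings alcohol 23 to the enal level without touching a stereocentre.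

Step 12
Reactants: 24 C15 enal
Product: 25 target CNP0268721.2
Conditions: NaClO2, NaH2PO4, 2-methylbut-2-ene, t-BuOH/H2O, rt
Reagents that add atoms: sodium chlorite [Na+].[O-]Cl=O
Why: The Pinnick oxidation converts the alpha-substituted acrolein into the acrylic acid under buffered, weakly acidic conditions that neither epimerise C8 nor open ring D or the lactone.

**Compound list**

1 | 4,4-dimethylcyclohex-2-en-1-one | CC1(C)CCC(=O)C=C1 | starting material
2 | 4,4-dimethylcyclohexa-2,5-dien-1-one | CC1(C)C=CC(=O)C=C1 | intermediate
3 | (E)-2-phenylethenylboronic acid | OB(O)/C=C/c1ccccc1 | starting material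
4 | (5R)-4,4-dimethyl-5-[(E)-2-phenylethenyl]cyclohex-2-en-1-one | O=C1C=CC(C)(C)[C@@H](/C=C/c2ccccc2)C1 | intermediate
5 | (5R)-6-(hydroxymethylidene)-4,4-dimethyl-5-[(E)-2-phenylethenyl]cyclohex-2-en-1-one | O=C1C=CC(C)(C)[C@@H](/C=C/c2ccccc2)C1=CO | intermediate
6 | trimethyl 2-phosphonoacrylate | C=C(C(=O)OC)P(=O)(OC)OC | starting material
7 | C10-quaternary keto aldehyde, C20 formyl cis and C9–C8 phosphono ester chain trans to the styryl group, C8 epimers | O=C[C@@]1(CC(C(=O)OC)P(=O)(OC)OC)C(=O)C=CC(C)(C)[C@H]1/C=C/c1ccccc1 | intermediate
8 | hydroxy ester (C20 reduced to CH2OH) | OC[C@@]1(CC(C(=O)OC)P(=O)(OC)OC)C(=O)C=CC(C)(C)[C@H]1/C=C/c1ccccc1 | intermediate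
9 | spiro alpha-phosphono delta-lactone enone, styryl on C5, C8 epimers | COP(=O)(OC)C1C[C@]2(COC1=O)C(=O)C=CC(C)(C)[C@H]2/C=C/c1ccccc1 | intermediate
10 | ozonide of 9 (1,2,4-trioxolane at C6) | COP(=O)(OC)C1C[C@]2(COC1=O)C(=O)C=CC(C)(C)[C@H]2C1OOC(O1)c1ccccc1 | intermediate
11 | C6 aldehyde | COP(=O)(OC)C1C[C@]2(COC1=O)C(=O)C=CC(C)(C)[C@H]2C=O | intermediate
12 | C6 primary alcohol | COP(=O)(OC)C1C[C@]2(COC1=O)C(=O)C=CC(C)(C)[C@H]2CO | intermediate
13 | B/C/D keto phosphono lactone, ring D closed, C8 epimers | COP(=O)(OC)C1C[C@]2(COC1=O)C(=O)C[C@H]3OC[C@@H]2C3(C)C | intermediate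
14 | C8 phenylselenide of 13 | COP(=O)(OC)C1([Se]c2ccccc2)C[C@]2(COC1=O)C(=O)C[C@H]3OC[C@@H]2C3(C)C | intermediate
15 | selenoxide of 14 | COP(=O)(OC)C1([Se](=O)c2ccccc2)C[C@]2(COC1=O)C(=O)C[C@H]3OC[C@@H]2C3(C)C | intermediate
16 | C8=C9 unsaturated alpha-phosphono spirolactone | COP(=O)(OC)C1=C[C@]2(COC1=O)C(=O)C[C@H]3OC[C@@H]2C3(C)C | intermediate
17 | 5-bromo-2-methylpent-2-ene | CC(C)=CCCBr | starting material
18 | 4-methylpent-3-enylmagnesium bromide | CC(C)=CCC[Mg]Br | intermediate
19 | C9 4-methylpent-3-enyl phosphonate adduct (drawn protonated at C8, chain cis to C1 on ring B) | COP(=O)(OC)C1[C@@H](CCC=C(C)C)[C@]2(COC1=O)C(=O)C[C@H]3OC[C@@H]2C3(C)C | intermediate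
20 | alpha-methylene spirolactone with the 4-methylpent-3-enyl chain on C9 (key-step precursor) | CC(C)=CCC[C@@H]1C(=C)C(=O)OC[C@]12C(=O)C[C@H]3OC[C@@H]2C3(C)C | intermediate
21 | C8=C7 dichloroaluminium enolate, ring A closed | C=C(C)[C@@H]1CC[C@@H]2C(C1)=C(O[Al](Cl)Cl)OC[C@]21C(=O)C[C@H]2OC[C@@H]1C2(C)C | intermediate
22 | isopropenyl spirolactone (15-deoxy target; C10 and isopropenyl equatorial, C7 axial on ring A) | C=C(C)[C@@H]1CC[C@@H]2[C@H](C1)C(=O)OC[C@]21C(=O)C[C@H]2OC[C@@H]1C2(C)C | intermediate
23 | C15 allylic alcohol | C=C(CO)[C@@H]1CC[C@@H]2[C@H](C1)C(=O)OC[C@]21C(=O)C[C@H]2OC[C@@H]1C2(C)C | intermediate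
24 | C15 enal | C=C(C=O)[C@@H]1CC[C@@H]2[C@H](C1)C(=O)OC[C@]21C(=O)C[C@H]2OC[C@@H]1C2(C)C | intermediate
25 | CNP0268721.2 (3R,5R,8S,9R,10S,13R) | C=C(C(=O)O)[C@@H]1CC[C@@H]2[C@H](C1)C(=O)OC[C@]21C(=O)C[C@H]2OC[C@@H]1C2(C)C | target

**Step count and risks**

Total step count: 12. Longest linear sequence: 12 steps (1 → 25).

**Step 10 (labelled step).**
- What may go wrong: the alkene may add to the aluminium-complexed C1 ketone, which is a competing six-membered carbonyl-ene closure. Ring D may open by Lewis-acid-assisted beta-elimination. The C16 cation may undergo hydride shift or chloride capture instead of losing a methyl proton.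
- Fallback: the fallback uses known radical chemistry, sets out from 20 and returns at 22.
- NBS in aqueous THF at 0 °C should convert only the electron-rich trisubstituted alkene into bromohydrin F1.
- Bu3SnH and AIBN in benzene at 80 °C (slow addition) generate the C13 radical. This radical should close in the known 6-endo Giese mode onto C14 of the alpha-substituted acrylate unit, through a chair with the carbinol carbon equatorial, to give tertiary alcohol F2. C8 can be equilibrated with DBU to the cis fusion if needed.
- Dehydration of F2 with SOCl2 in pyridine at 0 °C should then give 22.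

**Step 9.**
- What may go wrong: facial selectivity at C9 may be poor or reversed, addition next to the spiro centre may be slow, or the reagent may add 1,2 to the ketone.
- Fallback: the fallback inverts the order of bond formation at C9, sets out from 16 and returns at 19.
- The wrongly configured adduct, C9-epimeric phosphonate F3, is selenenylated (NaH, PhSeCl) to selenide F4.
- F4 is oxidised with one equivalent of 3-chloroperbenzoic acid at −78 °C to selenoxide F5.
- On warming, F5 eliminates to the chain-bearing unsaturated phosphono lactone F6.
- Conjugate hydride reduction of F6 (NaBH4, THF/MeOH, −78 °C) should deliver hydrogen to the same preferred face and so turn the chain to the required side, giving 19.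
- Compound 19 is then olefinated with K2CO3 and aqueous formaldehyde to 20.

**Step 11.**
- What may go wrong: oxidation may compete at the tertiary allylic C13–H, conversion may be slow, or over-oxidation may occur.
- Fallback: the fallback sets out from 22 and returns at 24.
- Ene-type allylic chlorination with NaOCl and CeCl3·7H2O in CH2Cl2/H2O should give allylic chloride F7.
- F7 is oxidised with N-methylmorpholine N-oxide and NaHCO3 in MeCN (amine-oxide variant of the Kornblum oxidation) to enal 24.

**Further compounds**

F1 | step 10 | bromohydrin of 20 (Br on C13, OH on C16, C13 epimers) | CC(C)(O)C(Br)CC[C@@H]1C(=C)C(=O)OC[C@]12C(=O)C[C@H]3OC[C@@H]2C3(C)C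
F2 | step 10 | ring A closed tertiary alcohol (2-hydroxypropan-2-yl group on C13) | CC(C)(O)[C@@H]1CC[C@@H]2[C@H](C1)C(=O)OC[C@]21C(=O)C[C@H]2OC[C@@H]1C2(C)C
F3 | step 9 | C9 epimer of 19 | COP(=O)(OC)C1[C@H](CCC=C(C)C)[C@]2(COC1=O)C(=O)C[C@H]3OC[C@@H]2C3(C)C
F4 | step 9 | C8 phenylselenide of F3 | COP(=O)(OC)C1([Se]c2ccccc2)[C@H](CCC=C(C)C)[C@]2(COC1=O)C(=O)C[C@H]3OC[C@@H]2C3(C)C
F5 | step 9 | selenoxide of F4 | COP(=O)(OC)C1([Se](=O)c2ccccc2)[C@H](CCC=C(C)C)[C@]2(COC1=O)C(=O)C[C@H]3OC[C@@H]2C3(C)C
F6 | step 9 | C8=C9 unsaturated phosphono spirolactone bearing the chain on C9 | COP(=O)(OC)C1=C(CCC=C(C)C)[C@]2(COC1=O)C(=O)C[C@H]3OC[C@@H]2C3(C)C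
F7 | step 11 | C15 allylic chloride | C=C(CCl)[C@@H]1CC[C@@H]2[C@H](C1)C(=O)OC[C@]21C(=O)C[C@H]2OC[C@@H]1C2(C)C
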